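**Amounts.** Count in percent of the starting material charged: what has left the starting material and is not side product has passed the coupling. On Friday's last reading that is 80.5 %, yet target stands at 2.3 %.

| flask | starting material | coupling partner | remark | time |
|---|---|---|---|---|
| Friday's | 0.036 M | 1.3 equiv | run made earlier |  |
| Saturday's | 0.036 M | 0.65 equiv | run made earlier |  |
| south | 0.036 M | 1.30 equiv | everything together at the start | 2.5 d |
| south-west | 0.036 M (fed, over 40 h) | 1.30 equiv | all else is in the flask from the start; the feed brings no volume worth counting | 2.5 d |
| east | 0.036 M | 1.30 equiv (fed, over 40 h) | all else is in the flask from the start; the feed brings no volume worth counting | 2.5 d |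

| run | time / h | target / % | side product / % | starting material / % |
|---|---|---|---|---|
| Friday's | 2.50 | 36.8 | 13.5 | 33.6 |
| Friday's | 8.00 | 19.7 | 17.6 | 11.5 |
| Friday's | 12.0 | 10.5 | 17.5 | 7.4 |
| Friday's | 20.0 | 4.8 | 18.5 | 3.9 |
| Friday's | 30.0 | 3.3 | 17.9 | 2.0 |
| Friday's | 40.0 | 2.3 | 18.2 | 1.3 |
| Saturday's | 0.417 | 9.6 | 5.8 | 84.4 |
| Saturday's | 1.33 | 19.3 | 13.5 | 64.3 |
| Saturday's | 2.00 | 21.5 | 16.5 | 54.1 |
| Saturday's | 3.00 | 21.7 | 20.8 | 44.8 |
| Saturday's | 5.00 | 19.2 | 25.0 | 32.8 |
| Saturday's | 6.00 | 17.6 | 27.1 | 29.6 |

(scatter of a reading: 0.3 percentage points)

* the best flask by share of target in target plus side product; "all alike" if 1.5 percentage points covers them all (south / south-west / east / all alike)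
* share of target in target plus side product at the end, south
* share of target in target plus side product at the end, south-west
* share of target in target plus side product at the end, east

- a species is counted by the starting material in it: one side product counts as two
- the numbers in the tables scatter with a standard deviation of 0.3 percentage points

**Survival ratio.** Call target over coupled material the survival ratio, 2.86 % on that reading.

**Two extremes.** If target lasted, you would get 81.6 % in south, which has Friday's charge; if target vanished, zero. Friday's early target half-life reads 5.25 h, far shorter than the run, so the high extreme is out. But target's fractional loss per hour reads less late in Friday's run than in its middle, so I take the ratio as a floor, and the selectivity then follows the side product. That gives me 11.2 % for south.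

**Fed flasks.** On Saturday's run, side product reads 37.2 % of the starting material lost at first and 65.6 % late, although [starting material] fell, so I read that [coupling partner] fades. I expect both fed flasks to run long with little partner working, so I give each Saturday's overall side share, which yields 4.37 %, and I put south first.

The forecast, reasoning that “low A suppresses dimer”, chose south-west, with 7 %, 30 % and 4 %.

**Result.** The flasks give 13.3 % for south, 3.90 % for south-west and 2.21 % for east, so the best is south.

    starting material + coupling partner → target (k = 12.0 M⁻¹ h⁻¹)
    2 starting material → side product (k = 2.20 M⁻¹ h⁻¹)
    target ⇌ isomer of the product (K = 29.0, k = 0.240 h⁻¹)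
    2 coupling partner → homo dimer (k = 1.70 M⁻¹ h⁻¹)

**Fast balance.** In south, target and isomer of the product relax into each other with a half-life of 0.116 d, short against the 2.5 d of the run. The survival ratio, 2.86 % on Friday's reading, stands at 3.45 % in south and 3.38 % in east, while side product stands at 18.3 % in south and 59.9 % in east.

The runs were generated by integration for substances that don't exist.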